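## Structural features

The target is a germacranolide: a ten-membered carbocycle C1–C10 fused along C6–C7 to an α-methylene-γ-butyrolactone (O6, C12, C11=C13). The carbocycle holds a ketone at C2 between two allylic methylenes: C3 leads to the trisubstituted C4=C5 alkene, which carries the acetoxymethyl carbon C15, and C1 leads to the exocyclic C10=C14 methylene; a second acetate sits on C8. C6 (R), C7 (R) and C8 (S) are contiguous stereocentres: O6 and the C11 branch are trans on the lactone, and the C8 acetoxy group lies on the ring face opposite to the C11 branch. The fragile elements are the doubly β,γ-unsaturated ketone (it slips into conjugation under acid or base), the α-methylene lactone (a Michael acceptor), the allylic C15 acetate and the medium-ring diene, which invites transannular reactions under acid. The real difficulty is twofold: the geometry of C4=C5 (C15 cis to C6, so the ring carbons C3 and C6 are trans) and the closure of the ten-membered ring with control at C8. Two features are exploited. O15 and O6 are both oxygenated and cis across C4=C5, so one silicon atom can bridge them into a seven-membered ring (C4, C5, C6, O6, Si, O15, C15) in which a metathesis-made alkene can only be cis. And C2 is flanked by two like 2-methyleneallyl units (C3–C4–C15 and C1–C10–C9), so one 1,3-dithiane carbon can carry both arms and mask the ketone to the end.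

## Logic of the disconnections

**36 from 35.** Only C2 changes: the two C2–S bonds are exchanged for the C2=O bond. Keeping C2 masked to the end means the doubly β,γ-unsaturated ketone never meets base, fluoride or hydride. The forward step must be an oxidative, near-neutral hydrolysis that spares the α-methylene lactone, both acetates and three alkenes and sets no free thiol loose.

**35 from 34 from 32.** The O15–acetyl bond and then the lactone C12–O6 bond are cut, and the two Si–O bonds are restored. In 32, O6 and O15 are still tied to silicon and C12 is a free acid. One fluoride treatment then frees both oxygens, O6 closes the five-membered lactone, and O15 is the only hydroxyl left to acetylate. This requires O8 to be acylated beforehand, so that C12 can only be captured by O6.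

**32 from 31 from 30.** C12 is taken back from acid to aldehyde to silyl ether (C12–O bonds only). A C12 acyl group must not exist while O8 is a free alkoxide, or the isomeric 8,12-lactone would form. The forward oxidations must spare the thioacetal sulfur and the silicon bridge.

**30 from 29 from 27.** After the O8–acetyl bond, the C8–C9 bond is cut. This opens the ten-membered ring to a C8 aldehyde and a C9 allylic chloride on the same molecule. The 2-substituted allyl unit is symmetric, so the C10=C14 methylene comes out of the bond formation unchanged. The forward step must be a chemoselective carbonyl allylation at high dilution that chooses the right face of the aldehyde next to C7.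

**27 from 26 from 25.** C8 is adjusted from aldehyde to alcohol to acetate (C8–O bonds only). An acetate is chosen because hydride removes it at low temperature beside the silicon groups and the allylic chloride.

**25 from 24.** The C4=C5 bond is cut to a C5 vinyl group and a C4 methylene, both hanging from the O6–Si–O15 bridge. This is the strategic cut: it turns a geometry problem into a ring-size problem and joins two halves of similar size. The forward step must choose the C4 methylene over the C10 and C11 methylenes and must tolerate sulfur.

**24 from 14, 21 and 22.** Two Si–O bonds are cut. This gives the chiral eastern vinyl carbinol 14 (C5–C8, C11–C13, both stereocentres) and the achiral western alcohol 21 (C1–C4, C9, C10, C14, C15). The hindered secondary hydroxyl must be silylated first and only once.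

**21 from 20, from 17 and 18; 17 from 15 and 4.** After the protecting Si–O15 bond, the C1–C2 and C2–C3 bonds are cut at the thioacetal carbon, which acts as an acyl-anion equivalent twice. The order is dictated: a lithiated thioacetal carbon that already carries the chloromethylallyl arm would close onto its own chloride to a methylenecyclobutane. So the oxygenated arm goes on first (from 4) and the chloride arm last (from 18, in excess). This also avoids a statistical mono-hydrolysis of a symmetric bis-chloride.

**14 from 13 from 12, from 9 and 10.** The acetate O–acyl bond, the C8–N bond (by reduction) and then the C6–C7 bond are cut. With the chain C5–C6–C7–C8 drawn in zigzag, the C6 hydroxyl and the C7 branch are syn, the pattern of an auxiliary-controlled syn aldol reaction. Both stereocentres arise in one step, and the 1,3-diol that follows lets the C8 acetate be placed by simple primary-over-secondary selectivity. The forward step requires α-selective reaction of a deconjugated dienolate without drift of the β,γ-alkene into conjugation.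

**9 from 6 and 7; 6 from 4; 4 from 2 from 1.** The N–acyl bond, the C7–C8 bond (carboxylation of an allyl metal), a C–Cl bond and an O–Si bond are cut. Intermediate 4 serves both halves of the molecule. The forward steps must keep a primary triethylsilyl ether through organometallic and mildly acidic work-up conditions.

## Other disconnections considered

**Alternative 1:** The cut is C2–C3, made possible by a temporary C5–C10 bond. The ten-membered ring is folded back to a cyclohexanol A1 (ring C5–C10) that carries a vinyl group on the C10 carbinol and a 3-silyloxyprop-1-en-2-yl group on C5. In the forward step the potassium alkoxide of A1 (KH, 18-crown-6) would undergo an anionic oxy-Cope [3,3] shift that forms C2–C3, breaks C5–C10 and gives cyclodecenone A2 with C4=C5 in place.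
- In its favour: the medium ring grows from an unstrained six-membered ring without high dilution. C6, C7 and C8 and the lactone are set on a rigid cyclohexane, where C8 is easier to control than in a macrocyclisation; on this point the alternative is the better plan.
- Against it here: A2 has its carbonyl at C10 and a bare CH2 at C2. The C10 methylene, the C11 methylene and above all the C2 ketone (oxidation of a ring CH2 with no handle) would all have to be introduced on a sensitive medium ring.
- Structure: it suits germacranes oxidised at C10 or C1 and suits a C2 ketone poorly.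
- Mechanism: the alkene geometry rests on a chair-over-boat preference of the pericyclic transition state, whereas the chosen plan enforces it by ring size.
- Step economy: the ring-forming stage would be equal or shorter, but the adjustments after A2 would make the whole longer.

**Alternative 2:** The cut is C8–C9, reached by excising an oxygen. The substrate is an eleven-membered cyclic ether A3 in which oxygen links C8 (bearing a tributylstannyl group) to C14, with C9 as an exocyclic methylene on C10. In the forward step tin–lithium exchange (n-BuLi, −78 °C) would give an α-alkoxy carbanion at C8 that attacks C9 in a [2,3] Wittig–Still shift. The O–C14 bond breaks and the ten-membered carbocycle A4 appears with the C8 hydroxyl and the C10=C14 methylene.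
- In its favour: it makes the same bond as step 15 of the chosen route, but the configuration at C8 is transferred from the stannane carbon. That is in principle more reliable than the facial selectivity of a chromium allylation, so here the alternative is the better. It also needs no enolisable aldehyde next to C7 at the ring-forming stage.
- Against it here: A3 is itself a macrocycle that must first be closed by etherification. It needs a configurationally defined α-alkoxystannane next to C7, so the stereochemical problem is moved and not removed. An alkyllithium must act beside a thioacetal and three silyl ethers, and a [1,2] shift can compete.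
- Structure: it leaves the C4=C5 geometry to another step, so it is compatible with the chosen key step and does not replace it; on protecting-group pattern the two plans are equal.
- Mechanism: a concerted sigmatropic shift versus a metal-mediated addition.
- Step economy: at least three steps more (stannylation, ether ring closure, exchange).

**Alternative 3:** The cut is C5–C6. The substrate is the open chain A5 with a C5 iodoalkene (iodine cis to C15) and a C6 aldehyde. In the forward step divalent chromium, regenerated at the cathode, with a nickel co-catalyst (NiCl2) would turn the iodoalkene into an alkenylchromium that adds to the aldehyde. This closes the ring and gives allylic alcohol A6.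
- In its favour: the alkene geometry is carried in by the iodoalkene and retained. Chromium is used catalytically, which is better than the stoichiometric CrCl2 of step 15. The free C2 ketone is tolerated, so no thioacetal has to be removed at the end; on this the alternative is equal or better.
- Against it here: C6 would be created in the macrocyclisation next to C7, the same kind of uncertainty that the chosen route has at C8 (equal on this point). The C6 aldehyde is α-branched, β,γ-unsaturated and epimerisable at C7. The free doubly β,γ-unsaturated ketone must survive every step up to A5. The stereodefined trisubstituted iodoalkene needs its own selective synthesis, which is the problem the silicon tether solves by ring size. Closing a ten-membered ring through an sp2 carbon to a ring-trans alkene is strained.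
- Mechanism: polar addition of an alkenylmetal versus metathesis.
- Step economy: similar.

Key step: step 12

Remark on the chemistry: atoms are labelled C1–C15 as in the germacrane skeleton of the target in every fragment; 2-methylidenepropane-1,3-diol, (4S)-4-benzyl-1,3-oxazolidin-2-one and acrolein are taken as commercial.

## Route

Step 1
Reactants: 1 2-methylidenepropane-1,3-diol
Product: 2 2-{[(triethylsilyl)oxy]methyl}prop-2-en-1-ol
Conditions: NaH (1.0 equiv), THF, 0 °C to rt; Et3SiCl (1.0 equiv), rt
Reagents that add atoms: chlorotriethylsilane, CC[Si](Cl)(CC)CC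
Why: One equivalent of NaH gives a sparingly soluble mono-alkoxide of the symmetric diol that is silylated once (O-silylation of an alkoxide), so the mono-ether should predominate over the bis-ether.

Step 2
Reactants: 2 2-{[(triethylsilyl)oxy]methyl}prop-2-en-1-ol
Product: 4 {[2-(chloromethyl)prop-2-en-1-yl]oxy}triethylsilane, via allylic mesylate 3 (not isolated)
Conditions: MeSO2Cl, 2,4,6-collidine, LiCl, DMF, 0 °C to rt
Reagents that add atoms: lithium chloride, [Li+].[Cl-]
Why: Mesylation and in situ chloride displacement (SN2) convert the allylic alcohol into the chloride under buffered, non-acidic conditions that keep the triethylsilyl ether; the allyl unit is symmetric, so direct and allylic displacement give the same product.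

Step 3
Reactants: 4 {[2-(chloromethyl)prop-2-en-1-yl]oxy}triethylsilane
Product: 6 3-{[(triethylsilyl)oxy]methyl}but-3-enoic acid, via allylmagnesium chloride 5 (not isolated)
Conditions: Mg turnings (activated by BrCH2CH2Br), THF, 0 °C, slow addition; CO2 (gas), −40 °C; aq. NaH2PO4 (pH 4–5)
Reagents that add atoms: carbon dioxide, O=C=O
Why: Magnesium insertion into the allylic chloride (slow addition to excess metal against Wurtz coupling) and carboxylation of the allylic Grignard reagent form C7–C8 and give the β,γ-unsaturated acid; both allyl termini are equivalent. The acid is set free at pH 4–5 and used without storage so that the silyl ether is not cleaved.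

Step 4
Reactants: 6 3-{[(triethylsilyl)oxy]methyl}but-3-enoic acid; 7 (4S)-4-benzyl-1,3-oxazolidin-2-one
Product: 9 (4S)-4-benzyl-3-(3-{[(triethylsilyl)oxy]methyl}but-3-enoyl)-1,3-oxazolidin-2-one, via mixed pivalic anhydride 8 (not isolated)
Conditions: t-BuCOCl, Et3N, THF, −20 °C; then lithium salt of 7 (from 7 and n-BuLi, THF, −78 °C), −78 to 0 °C
Reagents that add atoms: none
Why: The lithiated oxazolidinone attacks the less hindered carbonyl of the mixed anhydride (N-acylation of a chiral auxiliary) at −78 °C, where a β,γ-unsaturated acyl group should not move into conjugation.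

Step 5
Reactants: 9 (4S)-4-benzyl-3-(3-{[(triethylsilyl)oxy]methyl}but-3-enoyl)-1,3-oxazolidin-2-one; 10 prop-2-enal
Product: 12 (4S)-4-benzyl-3-[(2S,3R)-3-hydroxy-2-(3-[(triethylsilyl)oxy]prop-1-en-2-yl)pent-4-enoyl]-1,3-oxazolidin-2-one, via boron dienolate 11 (not isolated)
Conditions: n-Bu2BOTf, Et3N, CH2Cl2, −78 to 0 °C; 10, −78 to 0 °C; pH 7 phosphate buffer, MeOH, 30% H2O2, 0 °C
Reagents that add atoms: none
Why: Soft enolisation gives the (Z)-boron dienolate, which reacts at its α-carbon (C7) with the aldehyde through a closed Zimmerman–Traxler chair (Evans syn aldol reaction). The benzyl group of the auxiliary shields one enolate face and so sets C7, and the chair places the new C6 hydroxyl syn to the C7 branch, which is the 6R,7R arrangement of the target (2S,3R in this compound by priority).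

Step 6
Reactants: 12 (4S)-4-benzyl-3-[(2S,3R)-3-hydroxy-2-(3-[(triethylsilyl)oxy]prop-1-en-2-yl)pent-4-enoyl]-1,3-oxazolidin-2-one
Product: 13 (2R,3R)-2-(3-[(triethylsilyl)oxy]prop-1-en-2-yl)pent-4-ene-1,3-diol
Conditions: LiBH4, MeOH (1 equiv), THF, 0 °C
Reagents that add atoms: none
Why: LiBH4 reduces the activated imide carbonyl chemoselectively (reductive removal of the auxiliary), releasing the primary C8 alcohol and the recoverable oxazolidinone without touching the silyl ether or the stereocentres.

Step 7
Reactants: 13 (2R,3R)-2-(3-[(triethylsilyl)oxy]prop-1-en-2-yl)pent-4-ene-1,3-diol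
Product: 14 (2R,3R)-3-hydroxy-2-(3-[(triethylsilyl)oxy]prop-1-en-2-yl)pent-4-en-1-yl acetate
Conditions: AcCl (1.05 equiv), 2,4,6-collidine, CH2Cl2, −78 °C
Reagents that add atoms: acetyl chloride, CC(Cl)=O
Why: Acetyl chloride with a hindered pyridine base at −78 °C acylates the primary hydroxyl much faster than the hindered secondary allylic one (kinetically selective acylation), so O6 stays free for the tether.

Step 8
Reactants: 15 1,3-dithiane; 4 {[2-(chloromethyl)prop-2-en-1-yl]oxy}triethylsilane
Product: 17 triethyl({2-[(1,3-dithian-2-yl)methyl]prop-2-en-1-yl}oxy)silane, via 2-lithio-1,3-dithiane 16 (not isolated)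
Conditions: n-BuLi, THF, −30 °C; then 4, −78 to 0 °C
Reagents that add atoms: none
Why: 2-Lithio-1,3-dithiane is an acyl-anion equivalent that displaces the primary allylic chloride (Corey–Seebach alkylation) and forms C2–C3.

Step 9
Reactants: 17 triethyl({2-[(1,3-dithian-2-yl)methyl]prop-2-en-1-yl}oxy)silane; 18 3-chloro-2-(chloromethyl)prop-1-ene
Product: 20 ({2-[(2-[2-(chloromethyl)prop-2-en-1-yl]-1,3-dithian-2-yl)methyl]prop-2-en-1-yl}oxy)triethylsilane, via lithiated thioacetal 19 (not isolated)
Conditions: n-BuLi, THF, −20 °C; then added to 18 (3 equiv), THF, −78 to −20 °C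
Reagents that add atoms: none
Why: A second metalation at C2 and alkylation with an excess of the bis-electrophile form C1–C2 and leave one allylic chloride for the later ring closure. The chloride arm goes on last because a lithiated dithiane that already carried it would cyclise to a methylenecyclobutane.

Step 10
Reactants: 20 ({2-[(2-[2-(chloromethyl)prop-2-en-1-yl]-1,3-dithian-2-yl)methyl]prop-2-en-1-yl}oxy)triethylsilane
Product: 21 2-({2-[2-(chloromethyl)prop-2-en-1-yl]-1,3-dithian-2-yl}methyl)prop-2-en-1-ol
Conditions: AcOH–THF–H2O (3:1:1), rt
Reagents that add atoms: none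
Why: A primary triethylsilyl ether is hydrolysed by dilute acetic acid at room temperature (acidic desilylation), conditions that affect neither the thioacetal nor the allylic chloride.

Step 11
Reactants: 14 (2R,3R)-3-hydroxy-2-(3-[(triethylsilyl)oxy]prop-1-en-2-yl)pent-4-en-1-yl acetate; 22 dichlorodi(propan-2-yl)silane; 21 2-({2-[2-(chloromethyl)prop-2-en-1-yl]-1,3-dithian-2-yl}methyl)prop-2-en-1-ol
Product: 24 mixed diisopropylsilylene acetal joining O6 of 14 to O15 of 21 (6R,7R), via chlorosilane 23 (not isolated)
Conditions: 22 (1.1 equiv), imidazole, CH2Cl2, 0 °C to rt; then 21, imidazole, DMF, rt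
Reagents that add atoms: none
Why: The hindered secondary alcohol reacts once with the dichlorosilane (a second secondary alkoxide is too hindered to enter), and the chlorosilane is then captured by the primary alcohol: stepwise formation of a mixed dialkoxysilane. The base-buffered medium keeps the triethylsilyl ether and the acetate in place.

Step 12
Reactants: 24 mixed diisopropylsilylene acetal joining O6 of 14 to O15 of 21 (6R,7R)
Product: 25 (2R)-2-[(4R)-6-({2-[2-(chloromethyl)prop-2-en-1-yl]-1,3-dithian-2-yl}methyl)-2,2-di(propan-2-yl)-4,7-dihydro-1,3,2-dioxasilepin-4-yl]-3-{[(triethylsilyl)oxy]methyl}but-3-en-1-yl acetate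
Conditions: RuCl2(=CH-C6H4-2-O-i-Pr)(H2IMes) (second-generation Hoveyda–Grubbs catalyst; H2IMes = 1,3-dimesitylimidazolidin-2-ylidene), 10 mol %, toluene (0.005 M), 80 °C, argon sparge
Reagents that add atoms: none
Why: The ruthenium alkylidene exchanges onto the monosubstituted C5 vinyl group, and the C5 alkylidene undergoes [2+2] cycloaddition with the C4 methylene held nearby by the O6–Si–O15 bridge; cycloreversion of the ruthenacyclobutane gives the C4=C5 bond and a ruthenium methylidene that leaves as ethene. The closest known reaction type is ring-closing metathesis of mixed bis-allylic dialkoxysilanes to 4,7-dihydro-1,3,2-dioxasilepines, including cases that give trisubstituted alkenes. The only ring closed is the seven-membered dioxasilepine (C4, C5, C6, O6, Si, O15, C15), formed by intramolecular alkene metathesis; an alkene inside a seven-membered ring can only be cis, which places C15 cis to C6 and C3 trans to C6 as in the target. No stereocentre is created, and C6 and C7 are not touched by the metal. The step needs alkene geometry and a choice between like methylene groups: ring size fixes the geometry, and the C4 methylene is the only 1,1-disubstituted alkene within reach. The C10 methylene could close only an eleven-membered ring (C5, C6, O, Si, O, C15, C4, C3, C2, C1, C10) and the C11 methylene only a cyclobutene. Metathesis between the two methylene arms to a tetrasubstituted spiro-cyclopentene is disfavoured because the catalyst loads on the vinyl group and not on 1,1-disubstituted alkenes. High dilution and removal of ethene hold back dimerisation through the vinyl group, and N-heterocyclic carbene ruthenium catalysts tolerate thioacetal sulfur.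

Step 13
Reactants: 25 dioxasilepine acetate (6R,7R)
Product: 26 (2R)-2-[(4R)-6-({2-[2-(chloromethyl)prop-2-en-1-yl]-1,3-dithian-2-yl}methyl)-2,2-di(propan-2-yl)-4,7-dihydro-1,3,2-dioxasilepin-4-yl]-3-{[(triethylsilyl)oxy]methyl}but-3-en-1-ol
Conditions: i-Bu2AlH (2.5 equiv), CH2Cl2, −78 °C; aq. KNaC4H4O6
Reagents that add atoms: none
Why: i-Bu2AlH cleaves the acetate by hydride addition at −78 °C (reductive ester cleavage), where the silyl ether, the dialkoxysilane, the thioacetal and the allylic chloride are inert. Carbonate in methanol is avoided because methoxide could displace the allylic chloride.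

Step 14
Reactants: 26 dioxasilepine C8 alcohol
Product: 27 (2S)-2-[(4R)-6-({2-[2-(chloromethyl)prop-2-en-1-yl]-1,3-dithian-2-yl}methyl)-2,2-di(propan-2-yl)-4,7-dihydro-1,3,2-dioxasilepin-4-yl]-3-{[(triethylsilyl)oxy]methyl}but-3-enal
Conditions: Dess–Martin periodinane, pyridine, CH2Cl2, 0 °C
Reagents that add atoms: none
Why: Dess–Martin oxidation under pyridine buffer gives the aldehyde without acid or strong base, which matters because the C7 hydrogen of this α-branched β,γ-unsaturated aldehyde is labile; the aldehyde is used at once (the C7 descriptor changes by priority only).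

Step 15
Reactants: 27 dioxasilepine C8 aldehyde
Product: 29 (6R,7R,8S) ten-membered C8 alcohol with C2 dithiane and O6–Si–O15 bridge, via allylchromium species 28 (not isolated)
Conditions: CrCl2 (10 equiv), NaI (0.2 equiv), THF–DMF (10:1), 25 °C, syringe-pump addition (final 0.002 M)
Reagents that add atoms: none
Why: Two one-electron transfers from divalent chromium turn the allylic chloride into a trivalent allylchromium species that adds through C9 to the C8 aldehyde in a chair-like six-membered transition state (intramolecular Nozaki–Hiyama allylation, a known way to close ten-membered germacrane rings); the symmetric allyl unit returns the C10=C14 methylene. Attack anti to the C6 branch (Felkin–Anh, C6 as the large group), with the C11 branch on the ring periphery, should give the 8S alcohol; this is the least secure stereochemical element of the route.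

Step 16
Reactants: 29 (6R,7R,8S) ten-membered C8 alcohol
Product: 30 (6R,7R,8S) ten-membered C8 acetate with C12 triethylsilyl ether
Conditions: Ac2O, pyridine, DMAP (cat.), CH2Cl2, 0 °C to rt
Reagents that add atoms: acetic anhydride, CC(=O)OC(C)=O
Why: Acylation of the secondary alcohol under nucleophilic catalysis; blocking O8 now prevents it from competing with O6 for C12 later.

Step 17
Reactants: 30 (6R,7R,8S) ten-membered C8 acetate with C12 triethylsilyl ether
Product: 31 (6R,7R,8S) ten-membered C12 enal
Conditions: (COCl)2, Me2SO, CH2Cl2, −78 to −30 °C; Et3N, −78 to 0 °C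
Reagents that add atoms: none
Why: Under Swern conditions the activated sulfoxide attacks the oxygen of a primary triethylsilyl ether, silicon leaves as its chloride and the alkoxysulfonium ion collapses to the aldehyde on addition of base (direct oxidation of primary triethylsilyl ethers). The bulkier diisopropylsilylene bridge should not be attacked.

Step 18
Reactants: 31 (6R,7R,8S) ten-membered C12 enal
Product: 32 (6R,7R,8S) ten-membered C12 acrylic acid
Conditions: NaClO2, NaH2PO4, 2-methylbut-2-ene (excess), t-BuOH–H2O, 0 °C
Reagents that add atoms: sodium chlorite, [Na+].[O-]Cl=O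
Why: Pinnick oxidation converts the enal into the acrylic acid without touching the alkenes; the hypochlorous acid by-product, which could oxidise sulfur, is trapped by the large excess of 2-methylbut-2-ene.

Step 19
Reactants: 32 (6R,7R,8S) ten-membered C12 acrylic acid
Product: 34 (6R,7R,8S) C15 hydroxy α-methylene lactone with C2 dithiane, via dihydroxy acid 33 (not isolated)
Conditions: HF·pyridine, pyridine, THF, 0 °C to rt; then pyridinium p-toluenesulfonate (cat.), CH2Cl2, rt
Reagents that add atoms: none
Why: Fluoride cleaves both Si–O bonds of the bridge (desilylation); the freed O6 hydroxyl is γ to the acid and closes the five-membered lactone under mild acid catalysis, the trans fusion being already fixed at C6 and C7. The primary O15 hydroxyl could only form an eight-membered lactone and stays free.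

Step 20
Reactants: 34 (6R,7R,8S) C15 hydroxy α-methylene lactone with C2 dithiane
Product: 35 (6R,7R,8S) 8,15-diacetate lactone with C2 dithiane
Conditions: Ac2O, pyridine, DMAP (cat.), CH2Cl2, 0 °C
Reagents that add atoms: acetic anhydride, CC(=O)OC(C)=O
Why: Acylation of the only remaining hydroxyl, the primary allylic O15.

Step 21
Reactants: 35 (6R,7R,8S) 8,15-diacetate lactone with C2 dithiane
Product: 36 (6R,7R,8S)-8,15-diacetoxy-2-oxogermacra-4,10(14),11(13)-trien-12,6-olide (C15 cis to C6), the target
Conditions: PhI(OCOCF3)2 (1.5 equiv), NaHCO3, MeCN–H2O (9:1), 0 °C, 10 min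
Reagents that add atoms: water, O
Why: Trivalent iodine oxidises one sulfur, the resulting thionium ion is hydrolysed (oxidative dethioacetalisation) and sulfur leaves as the cyclic disulfide, so no nucleophilic thiol is set free beside the α-methylene lactone. The bicarbonate buffer and the short reaction time protect the doubly β,γ-unsaturated ketone from acid-induced conjugation.

## Compound list

1 | 2-methylidenepropane-1,3-diol | C=C(CO)CO | starting material
2 | 2-{[(triethylsilyl)oxy]methyl}prop-2-en-1-ol | C=C(CO)CO[Si](CC)(CC)CC | intermediate
3 | 2-{[(triethylsilyl)oxy]methyl}prop-2-en-1-yl methanesulfonate | C=C(COS(C)(=O)=O)CO[Si](CC)(CC)CC | intermediate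
4 | {[2-(chloromethyl)prop-2-en-1-yl]oxy}triethylsilane | C=C(CCl)CO[Si](CC)(CC)CC | intermediate
5 | chlorido(2-{[(triethylsilyl)oxy]methyl}prop-2-en-1-yl)magnesium | C=C(C[Mg]Cl)CO[Si](CC)(CC)CC | intermediate
6 | 3-{[(triethylsilyl)oxy]methyl}but-3-enoic acid | C=C(CC(=O)O)CO[Si](CC)(CC)CC | intermediate
7 | (4S)-4-benzyl-1,3-oxazolidin-2-one | O=C1N[C@@H](Cc2ccccc2)CO1 | starting material
8 | 2,2-dimethylpropanoic 3-{[(triethylsilyl)oxy]methyl}but-3-enoic anhydride | C=C(CC(=O)OC(=O)C(C)(C)C)CO[Si](CC)(CC)CC | intermediate
9 | (4S)-4-benzyl-3-(3-{[(triethylsilyl)oxy]methyl}but-3-enoyl)-1,3-oxazolidin-2-one | C=C(CC(=O)N1[C@@H](Cc2ccccc2)COC1=O)CO[Si](CC)(CC)CC | intermediate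
10 | prop-2-enal (acrolein) | C=CC=O | starting material
11 | (Z)-dibutylboron dienolate of 9 (O–B cis to the C11 branch) | CCCCB(CCCC)O/C(N1[C@@H](Cc2ccccc2)COC1=O)=C\C(=C)CO[Si](CC)(CC)CC | intermediate
12 | (4S)-4-benzyl-3-[(2S,3R)-3-hydroxy-2-(3-[(triethylsilyl)oxy]prop-1-en-2-yl)pent-4-enoyl]-1,3-oxazolidin-2-one | C=C[C@@H](O)[C@H](C(=C)CO[Si](CC)(CC)CC)C(=O)N1[C@@H](Cc2ccccc2)COC1=O | intermediate
13 | (2R,3R)-2-(3-[(triethylsilyl)oxy]prop-1-en-2-yl)pent-4-ene-1,3-diol | C=C[C@@H](O)[C@H](C(=C)CO[Si](CC)(CC)CC)CO | intermediate
14 | (2R,3R)-3-hydroxy-2-(3-[(triethylsilyl)oxy]prop-1-en-2-yl)pent-4-en-1-yl acetate (eastern alcohol) | C=C[C@@H](O)[C@H](C(=C)CO[Si](CC)(CC)CC)COC(C)=O | intermediate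
15 | 1,3-dithiane | C1CSCSC1 | starting material
16 | 2-lithio-1,3-dithiane | [Li]C1SCCCS1 | intermediate
17 | triethyl({2-[(1,3-dithian-2-yl)methyl]prop-2-en-1-yl}oxy)silane | C=C(CC1SCCCS1)CO[Si](CC)(CC)CC | intermediate
18 | 3-chloro-2-(chloromethyl)prop-1-ene | C=C(CCl)CCl | starting material
19 | 2-lithio derivative of 17 (lithium on the dithiane C2) | [Li]C1(CC(=C)CO[Si](CC)(CC)CC)SCCCS1 | intermediate
20 | ({2-[(2-[2-(chloromethyl)prop-2-en-1-yl]-1,3-dithian-2-yl)methyl]prop-2-en-1-yl}oxy)triethylsilane | C=C(CCl)CC1(CC(=C)CO[Si](CC)(CC)CC)SCCCS1 | intermediate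
21 | 2-({2-[2-(chloromethyl)prop-2-en-1-yl]-1,3-dithian-2-yl}methyl)prop-2-en-1-ol (western alcohol) | OCC(=C)CC1(SCCCS1)CC(=C)CCl | intermediate
22 | dichlorodi(propan-2-yl)silane | CC(C)[Si](Cl)(Cl)C(C)C | starting material
23 | (2R,3R)-3-{[chlorodi(propan-2-yl)silyl]oxy}-2-(3-[(triethylsilyl)oxy]prop-1-en-2-yl)pent-4-en-1-yl acetate | C=C[C@@H](O[Si](Cl)(C(C)C)C(C)C)[C@H](C(=C)CO[Si](CC)(CC)CC)COC(C)=O | intermediate
24 | (2R,3R)-3-[({[2-({2-[2-(chloromethyl)prop-2-en-1-yl]-1,3-dithian-2-yl}methyl)prop-2-en-1-yl]oxy}di(propan-2-yl)silyl)oxy]-2-(3-[(triethylsilyl)oxy]prop-1-en-2-yl)pent-4-en-1-yl acetate (metathesis precursor; 6R,7R) | C=C[C@@H](O[Si](C(C)C)(C(C)C)OCC(=C)CC1(SCCCS1)CC(=C)CCl)[C@H](C(=C)CO[Si](CC)(CC)CC)COC(C)=O | intermediate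
25 | (2R)-2-[(4R)-6-({2-[2-(chloromethyl)prop-2-en-1-yl]-1,3-dithian-2-yl}methyl)-2,2-di(propan-2-yl)-4,7-dihydro-1,3,2-dioxasilepin-4-yl]-3-{[(triethylsilyl)oxy]methyl}but-3-en-1-yl acetate (C15 cis to C6) | CC(=O)OC[C@@H](C(=C)CO[Si](CC)(CC)CC)[C@@H]1O[Si](C(C)C)(C(C)C)OCC(CC2(SCCCS2)CC(=C)CCl)=C1 | intermediate
26 | (2R)-2-[(4R)-6-({2-[2-(chloromethyl)prop-2-en-1-yl]-1,3-dithian-2-yl}methyl)-2,2-di(propan-2-yl)-4,7-dihydro-1,3,2-dioxasilepin-4-yl]-3-{[(triethylsilyl)oxy]methyl}but-3-en-1-ol | OC[C@@H](C(=C)CO[Si](CC)(CC)CC)[C@@H]1O[Si](C(C)C)(C(C)C)OCC(CC2(SCCCS2)CC(=C)CCl)=C1 | intermediate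
27 | (2S)-2-[(4R)-6-({2-[2-(chloromethyl)prop-2-en-1-yl]-1,3-dithian-2-yl}methyl)-2,2-di(propan-2-yl)-4,7-dihydro-1,3,2-dioxasilepin-4-yl]-3-{[(triethylsilyl)oxy]methyl}but-3-enal (same spatial arrangement at C7 as 26) | O=C[C@@H](C(=C)CO[Si](CC)(CC)CC)[C@@H]1O[Si](C(C)C)(C(C)C)OCC(CC2(SCCCS2)CC(=C)CCl)=C1 | intermediate
28 | dichlorido-allylchromium derivative of 27 (trivalent chromium on C9 in place of chlorine) | O=C[C@@H](C(=C)CO[Si](CC)(CC)CC)[C@@H]1O[Si](C(C)C)(C(C)C)OCC(CC2(SCCCS2)CC(=C)C[Cr](Cl)Cl)=C1 | intermediate
29 | (6R,7R,8S)-8-hydroxy ten-membered carbocycle: C2 as 1,3-dithiane, C10=C14 methylene, C4=C5 with C15 cis to C6, O6 and O15 bridged by Si(i-Pr)2, C7 bearing C(=CH2)CH2OSiEt3 | C=C1CC2(SCCCS2)C/C3=C/[C@@H](O[Si](C(C)C)(C(C)C)OC3)[C@H](C(=C)CO[Si](CC)(CC)CC)[C@@H](O)C1 | intermediate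
30 | 8-O-acetate of 29 (6R,7R,8S) | C=C1CC2(SCCCS2)C/C3=C/[C@@H](O[Si](C(C)C)(C(C)C)OC3)[C@H](C(=C)CO[Si](CC)(CC)CC)[C@@H](OC(C)=O)C1 | intermediate
31 | C12 enal: as 30 with C7 bearing C(=CH2)CHO (6R,7R,8S) | C=C1CC2(SCCCS2)C/C3=C/[C@@H](O[Si](C(C)C)(C(C)C)OC3)[C@H](C(=C)C=O)[C@@H](OC(C)=O)C1 | intermediate
32 | C12 acid: as 30 with C7 bearing C(=CH2)CO2H (6R,7R,8S) | C=C1CC2(SCCCS2)C/C3=C/[C@@H](O[Si](C(C)C)(C(C)C)OC3)[C@H](C(=C)C(=O)O)[C@@H](OC(C)=O)C1 | intermediate
33 | 6,15-dihydroxy C12 acid (silicon bridge removed; same spatial arrangement at C6, C7, C8) | C=C1CC2(SCCCS2)C/C(CO)=C/[C@@H](O)[C@H](C(=C)C(=O)O)[C@@H](OC(C)=O)C1 | intermediate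
34 | (6R,7R,8S)-8-acetoxy-15-hydroxygermacra-4,10(14),11(13)-trien-12,6-olide with C2 as 1,3-dithiane | C=C1CC2(SCCCS2)C/C(CO)=C/[C@H]3OC(=O)C(=C)[C@@H]3[C@@H](OC(C)=O)C1 | intermediate
35 | (6R,7R,8S)-8,15-diacetoxygermacra-4,10(14),11(13)-trien-12,6-olide with C2 as 1,3-dithiane | C=C1CC2(SCCCS2)C/C(COC(C)=O)=C/[C@H]3OC(=O)C(=C)[C@@H]3[C@@H](OC(C)=O)C1 | intermediate
36 | (6R,7R,8S)-8,15-diacetoxy-2-oxogermacra-4,10(14),11(13)-trien-12,6-olide (C15 cis to C6 across C4=C5) | C=C1CC(=O)C/C(COC(C)=O)=C/[C@H]2OC(=O)C(=C)[C@@H]2[C@@H](OC(C)=O)C1 | target

## Step count and least certain steps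

Total: 21 steps. Longest linear sequence: 18 steps (steps 1–7, then 11–21); the western alcohol takes steps 8–10 from 4.

**Step 12 (key step).** Productive ring closure may be outrun by intermolecular metathesis at the C5 vinyl group or by metathesis between the two methylene arms. The reason is that the C4 methylene is a neopentyl-type 1,1-disubstituted alkene next to the fully substituted C2, and sulfur can reversibly occupy the metal. The fallback closes the dioxasilepine before the second arm is attached. It sets out from 17 and 14. Acidic desilylation of 17 (AcOH–THF–H2O) would give 2-[(1,3-dithian-2-yl)methyl]prop-2-en-1-ol F1. Silylation of 14 with 22 and then F1, as in step 11, would give the mixed silaketal F2. Metathesis with the same catalyst would close dioxasilepine F3, whose C4 methylene now stands next to a secondary carbon and has no competitor. i-Bu2AlH would remove the acetate to give alcohol F4. The O,C-dianion of F4 (t-BuLi, THF–HMPA, −78 °C) would be alkylated at C2 with 18, and the route is rejoined at 26.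

**Step 15.** Poor facial selectivity at the C8 aldehyde is the main risk, with intermolecular coupling and enolisation of 27 at C7 as lesser ones. The acyclic Felkin preference and the conformational demands of the forming ten-membered ring need not agree. The fallback corrects instead of controlling. It sets out from the 8R epimer of 29, alcohol F5, formed in the same reaction. A Mitsunobu reaction with acetic acid (PPh3, diisopropyl azodicarboxylate, toluene, 0 °C to rt) would invert C8 and install the acetate in one operation, returning at 30.

**Step 17.** The oxidative desilylation may stop at partial conversion, or chloride may begin to open the silicon bridge, because the activated sulfoxide has to discriminate between two kinds of Si–O bond in one molecule. The fallback separates deprotection from oxidation. It sets out from 30. Mild methanolysis (pyridinium p-toluenesulfonate, MeOH–CH2Cl2, 0 °C) would give the C12 allylic alcohol F6, and MnO2 in CH2Cl2 (allylic oxidation) would return at 31.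

**Step 18.** Oxidation at thioacetal sulfur by hypochlorous acid or chlorite may compete with oxidation of the aldehyde. The fallback takes the thioacetal off before the chlorite step. It sets out from 31. PhI(OCOCF3)2 in buffered aqueous MeCN would give keto enal F7, Pinnick oxidation would give keto acid F8, and HF·pyridine with lactonisation would give keto hydroxy lactone F9. Acetylation (Ac2O, pyridine, 0 °C) returns at 36. The price is that the doubly β,γ-unsaturated ketone must then pass three further steps, which is why this order is not the first choice.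

## Further compounds

F1 | step 12 | 2-[(1,3-dithian-2-yl)methyl]prop-2-en-1-ol | C=C(CO)CC1SCCCS1
F2 | step 12 | mixed diisopropylsilylene acetal joining O6 of 14 to the hydroxyl of F1 (6R,7R) | C=C[C@@H](O[Si](C(C)C)(C(C)C)OCC(=C)CC1SCCCS1)[C@H](C(=C)CO[Si](CC)(CC)CC)COC(C)=O
F3 | step 12 | (2R)-2-[(4R)-6-[(1,3-dithian-2-yl)methyl]-2,2-di(propan-2-yl)-4,7-dihydro-1,3,2-dioxasilepin-4-yl]-3-{[(triethylsilyl)oxy]methyl}but-3-en-1-yl acetate | CC(=O)OC[C@@H](C(=C)CO[Si](CC)(CC)CC)[C@@H]1O[Si](C(C)C)(C(C)C)OCC(CC2SCCCS2)=C1
F4 | step 12 | (2R)-2-[(4R)-6-[(1,3-dithian-2-yl)methyl]-2,2-di(propan-2-yl)-4,7-dihydro-1,3,2-dioxasilepin-4-yl]-3-{[(triethylsilyl)oxy]methyl}but-3-en-1-ol | OC[C@@H](C(=C)CO[Si](CC)(CC)CC)[C@@H]1O[Si](C(C)C)(C(C)C)OCC(CC2SCCCS2)=C1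
F5 | step 15 | 8R epimer of 29 (6R,7R,8R) | C=C1CC2(SCCCS2)C/C3=C/[C@@H](O[Si](C(C)C)(C(C)C)OC3)[C@H](C(=C)CO[Si](CC)(CC)CC)[C@H](O)C1
F6 | step 17 | C12 allylic alcohol: 30 with the triethylsilyl group removed (6R,7R,8S) | C=C1CC2(SCCCS2)C/C3=C/[C@@H](O[Si](C(C)C)(C(C)C)OC3)[C@H](C(=C)CO)[C@@H](OC(C)=O)C1
F7 | step 18 | keto enal: 31 with C2 as ketone (6R,7R,8S) | C=C1CC(=O)C/C3=C/[C@@H](O[Si](C(C)C)(C(C)C)OC3)[C@H](C(=C)C=O)[C@@H](OC(C)=O)C1
F8 | step 18 | keto acid: 32 with C2 as ketone (6R,7R,8S) | C=C1CC(=O)C/C3=C/[C@@H](O[Si](C(C)C)(C(C)C)OC3)[C@H](C(=C)C(=O)O)[C@@H](OC(C)=O)C1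
F9 | step 18 | (6R,7R,8S)-8-acetoxy-15-hydroxy-2-oxogermacra-4,10(14),11(13)-trien-12,6-olide | C=C1CC(=O)C/C(CO)=C/[C@H]2OC(=O)C(=C)[C@@H]2[C@@H](OC(C)=O)C1
A1 | alternative 1 | lactone-fused 1-vinyl-2-[3-(tert-butyldimethylsilyloxy)prop-1-en-2-yl]cyclohexanol (C5–C10 ring, vinyl and alkenyl trans, C8 silyl ether) | C=C[C@]1(O)C[C@H](O[Si](C)(C)C(C)(C)C)[C@H]2CC(=O)O[C@@H]2[C@H]1C(=C)CO[Si](C)(C)C(C)(C)C
A2 | alternative 1 | ten-membered C10 ketone (cyclodec-5-enone) with trans-lactone and both silyl ethers | O=C1CCC/C(CO[Si](C)(C)C(C)(C)C)=C/[C@H]2OC(=O)C[C@@H]2[C@@H](O[Si](C)(C)C(C)(C)C)C1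
A3 | alternative 2 | eleven-membered α-tributylstannyl allyl ether (O between C8 and C14, C9 as exocyclic methylene on C10) | C=C1CC2(SCCCS2)C/C(CO[Si](C)(C)C(C)(C)C)=C/[C@@H](O[Si](CC)(CC)CC)[C@H](C(=C)CO[Si](CC)(CC)CC)[C@H](OC1)[Sn](CCCC)(CCCC)CCCC
A4 | alternative 2 | ten-membered carbocycle with free C8 hydroxyl and C10 methylene | C=C1CC2(SCCCS2)C/C(CO[Si](C)(C)C(C)(C)C)=C/[C@@H](O[Si](CC)(CC)CC)[C@H](C(=C)CO[Si](CC)(CC)CC)[C@@H](O)C1
A5 | alternative 3 | open-chain C5 iodoalkene C6 aldehyde with free C2 ketone (iodine cis to C15) | C=C(CC(=O)C/C(CO[Si](C)(C)C(C)(C)C)=C/I)C[C@H](O[Si](C)(C)C(C)(C)C)[C@H](C=O)C(=C)CO[Si](CC)(CC)CC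
A6 | alternative 3 | ten-membered C6 allylic alcohol | C=C1CC(=O)C/C(CO[Si](C)(C)C(C)(C)C)=C/[C@@H](O)[C@H](C(=C)CO[Si](CC)(CC)CC)[C@@H](O[Si](C)(C)C(C)(C)C)C1
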